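**Plan**
- **Numbering and enabling feature.** Each half is numbered C1(OH), C2 (biaryl carbon), C3, C4(OMe), C4a, C5(OH), C6, C7(Me), C8, C8a. In the two oxygenated rings, C3=C2–C2'=C3' is a 2,3-disubstituted buta-1,3-diene, and the para oxygens at C1 and C4 are unlike.
- **Retrosynthesis.** O-methyl and protecting groups are removed first. C3–C4 and C3'–C4' are then cut (retro-6π, retro-4π) to a diene bearing two benzocyclobutenones, with C1 as silylated carbinol and C4 as carbonyl (latent ketene). Next C1–C2 and C1'–C2' are cut (dienyl anion + ketone), and last C1–C8a and C4–C4a (aryne + trioxygenated ethene).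
- **Four-membered ring.** The orcinol ring enters as an aryne. A [2+2] cycloaddition places the ketal carbon (C4) next to the benzyloxy group and brings the C1 oxygen along, so no C–H oxidation has to tell ring CH2, ArCH3 and OCH2Ph apart.
- **Assembly.** Two such ketones are joined to 2,3-distannylbutadiene by successive tin–lithium exchanges. Silylation and ketal hydrolysis give the thermolysis substrate, and both oxygenated naphthalene rings close in one operation.
- **Endgame.** The free C4 phenols are methylated, the silyl ethers removed and the benzyl ethers hydrogenolysed.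
- **Stereochemistry.** The target has no stereocentre. The two carbinol centres formed on the way are uncontrolled and vanish on aromatisation.

Key step: step 10

Assumption: the 2,2' axis carries only one non-hydrogen ortho substituent per ring (the C1 hydroxyl), so it is treated as freely rotating and the target as achiral, as drawn.

Step 1
Reactants: 1 orcinol (5-methylbenzene-1,3-diol)
Product: 2 2-iodo-5-methylbenzene-1,3-diol
Conditions: I2 (1 equiv), NaHCO3, H2O–THF, 0 °C to rt
Reagents that add atoms: iodine, II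
Why: Electrophilic aromatic iodination of the resorcinol phenoxide in aqueous hydrogencarbonate goes to the carbon between the two hydroxyls, as in the standard preparation of 2-iodoresorcinols, and one equivalent of iodine limits over-iodination.

Step 2
Reactants: 2 2-iodo-5-methylbenzene-1,3-diol
Product: 3 3-(benzyloxy)-2-iodo-5-methylphenol
Conditions: BnBr (1 equiv), K2CO3, acetone, reflux
Reagents that add atoms: benzyl bromide, BrCc1ccccc1
Why: Williamson etherification with one equivalent of halide desymmetrises the two equivalent phenols statistically, and unreacted diol and dibenzyl ether differ enough in polarity to be removed, the diol being recycled.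

Step 3
Reactants: 3 3-(benzyloxy)-2-iodo-5-methylphenol
Product: 4 3-(benzyloxy)-2-iodo-5-methylphenyl trifluoromethanesulfonate
Conditions: Tf2O, pyridine, CH2Cl2, 0 °C
Reagents that add atoms: triflic anhydride, O=S(=O)(OS(=O)(=O)C(F)(F)F)C(F)(F)F
Why: O-Sulfonylation of the remaining phenol gives an ortho-iodoaryl triflate, the established aryne precursor for halogen–lithium exchange at low temperature.

Step 4
Reactants: 4 3-(benzyloxy)-2-iodo-5-methylphenyl trifluoromethanesulfonate; 5 tris(trimethylsilyloxy)ethene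
Product: 10 2-(benzyloxy)-8,8-dimethoxy-4-methylbicyclo[4.2.0]octa-1,3,5-trien-7-ol (racemic), via aryllithium 6 (not isolated), via aryne 7 (not isolated), via tris(silyl) cycloadduct 8 (not isolated), via hydroxy ketone 9 (not isolated)
Conditions: n-BuLi, THF, −78 °C; then MeOH, HC(OMe)3, CSA (cat.), −78 °C to rt
Reagents that add atoms: methanol, CO; trimethyl orthoformate, COC(OC)OC
Why: Iodine–lithium exchange and loss of LiOTf give aryne 7, whose carbon remote from the benzyloxy group is attacked by the nucleophilic CH(OSiMe3) carbon of 5 so that the aryl anion, stabilised inductively next to oxygen, closes on the dioxocarbenium carbon (regioselective aryne–ketene silyl acetal [2+2] cycloaddition), after which acid methanolysis and orthoformate ketalisation exchange the labile silyl ketal for the dimethyl ketal and free the secondary alcohol, whose racemic centre is removed in step 5.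

Step 5
Reactants: 10 2-(benzyloxy)-8,8-dimethoxy-4-methylbicyclo[4.2.0]octa-1,3,5-trien-7-ol
Product: 11 2-(benzyloxy)-8,8-dimethoxy-4-methylbicyclo[4.2.0]octa-1,3,5-trien-7-one
Conditions: Dess–Martin periodinane, CH2Cl2, rt
Reagents that add atoms: none
Why: Dess–Martin oxidation turns the secondary benzocyclobutenol into the ketone under neutral conditions, so that no alkoxide able to trigger ring opening is formed and ketal, benzyl ether and aryl methyl group are left alone.

Step 6
Reactants: 12 1,4-dichlorobut-2-yne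
Product: 13 2,3-bis(trimethylstannyl)buta-1,3-diene
Conditions: Me3SnCl, Li, THF, 0 °C; then 12, −78 °C to rt
Reagents that add atoms: trimethyltin chloride, C[Sn](C)(C)Cl
Why: Twofold SN2' substitution by the stannyl anion: attack at an alkyne carbon expels the first chloride to give a (chloromethyl)allenylstannane, and attack at its central allene carbon expels the second, which is the known entry to 2,3-dimetallated butadienes from this dichloride.

Step 7
Reactants: 13 2,3-bis(trimethylstannyl)buta-1,3-diene; 11 2-(benzyloxy)-8,8-dimethoxy-4-methylbicyclo[4.2.0]octa-1,3,5-trien-7-one (two equivalents, added in two portions)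
Product: 18 7,7'-(buta-1,3-diene-2,3-diyl)bis[2-(benzyloxy)-8,8-dimethoxy-4-methylbicyclo[4.2.0]octa-1,3,5-trien-7-ol] (diastereomer mixture), via lithio(stannyl)butadiene 14 (not isolated), via stannylated alkoxide 15 (not isolated), via lithiated alkoxide 16 (not isolated), via dilithium dialkoxide 17 (not isolated)
Conditions: MeLi (1 equiv), THF, −78 °C; 11 (1 equiv); MeLi (1 equiv), −78 °C; 11 (1 equiv); AcOH, −78 °C
Reagents that add atoms: none
Why: Tin–lithium exchange of an alkenylstannane followed by 1,2-addition to a strained, non-enolisable cyclobutenone carbonyl is run twice in succession so that no vicinal dilithio species is needed, the ketal blocks the carbonyl next to the benzyloxy group, holding −78 °C until the acid quench suppresses oxyanion-accelerated ring opening, and the two carbinol centres form without control (meso and dl), which is harmless because both become sp2 in step 10.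

Step 8
Reactants: 18 7,7'-(buta-1,3-diene-2,3-diyl)bis[2-(benzyloxy)-8,8-dimethoxy-4-methylbicyclo[4.2.0]octa-1,3,5-trien-7-ol]
Product: 19 2,3-bis[2-(benzyloxy)-7-(tert-butyldimethylsilyloxy)-8,8-dimethoxy-4-methylbicyclo[4.2.0]octa-1,3,5-trien-7-yl]buta-1,3-diene (diastereomer mixture)
Conditions: TBSOTf, 2,6-lutidine, CH2Cl2, 0 °C to rt
Reagents that add atoms: tert-butyldimethylsilyl triflate, CC(C)(C)[Si](C)(C)OS(=O)(=O)C(F)(F)F
Why: Silyl triflate with a hindered pyridine base is the standard silylation of congested tertiary alcohols, the ketals cannot form enol ethers (no α-hydrogen), and any ketal lost on work-up would only anticipate step 9.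

Step 9
Reactants: 19 2,3-bis[2-(benzyloxy)-7-(tert-butyldimethylsilyloxy)-8,8-dimethoxy-4-methylbicyclo[4.2.0]octa-1,3,5-trien-7-yl]buta-1,3-diene
Product: 20 2,3-bis[2-(benzyloxy)-7-(tert-butyldimethylsilyloxy)-4-methyl-8-oxobicyclo[4.2.0]octa-1,3,5-trien-7-yl]buta-1,3-diene (diastereomer mixture)
Conditions: 2 M aq HCl, THF, rt
Reagents that add atoms: water, O
Why: Acid-catalysed ketal hydrolysis is helped by the ortho benzyloxy group, which stabilises the oxocarbenium ion at C4, whereas the hindered tertiary silyl ethers hydrolyse slowly and ionisation at C1 is disfavoured by ring strain and by the adjacent electron-poor carbon.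

Step 10
Reactants: 20 2,3-bis[2-(benzyloxy)-7-(tert-butyldimethylsilyloxy)-4-methyl-8-oxobicyclo[4.2.0]octa-1,3,5-trien-7-yl]buta-1,3-diene
Product: 26 5,5'-bis(benzyloxy)-1,1'-bis(tert-butyldimethylsilyloxy)-7,7'-dimethyl-2,2'-binaphthalene-4,4'-diol, via first vinylketene 21 (not isolated), via first keto tautomer 22 (not isolated), via half-expanded naphthol 23 (not isolated), via second vinylketene 24 (not isolated), via second keto tautomer 25 (not isolated)
Conditions: xylenes (degassed, 0.01 M), 140 °C, Ar
Reagents that add atoms: none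
Why: Heating cleaves the C1–C4 bond of one four-membered ring in a conrotatory 4π-opening to the o-quinoid vinylketene 21, whose ketene carbon C4 bonds to the diene terminus C3 in a 6π-electrocyclisation to give the 4(3H)-naphthalenone 22; enolisation to 23 restores the benzenoid ring, and the same sequence (24, 25) converts the second half. The closest known reaction is the Moore rearrangement of 4-alkenyl-4-oxycyclobutenones in its benzo-fused form, the thermal ring expansion of 2-alkenyl-2-silyloxybenzocyclobutenones to 1,4-dioxygenated naphthalenes, applied here twice in one molecule. Each new six-membered ring (C1, C2, C3, C4, C4a, C8a) closes by a thermally allowed disrotatory 6π-electrocyclisation of the C4=C4a/C8a=C1/C2=C3 triene, and because the diene offers each ketene only its own C2=C3 unit in linear conjugation the two closures are independent. No stereocentre is created and the two carbinol centres become sp2, so the meso and dl forms of 20 converge on one product. The step needs torquoselectivity, secured by the donor silyloxy group, which rotates outward and turns the alkenyl group toward the ketene, while an opening in the wrong sense can only reclose to the benzocyclobutenone because rearomatisation drives it back. It also needs the para oxygens to stay distinct, which follows from the mechanism (ketene oxygen free at C4 beside the peri C5 benzyloxy group, carbinol oxygen still silylated at C1), and high dilution with exclusion of oxygen keeps the ketene from acylating product naphthol and the product from oxidising.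

Step 11
Reactants: 26 5,5'-bis(benzyloxy)-1,1'-bis(tert-butyldimethylsilyloxy)-7,7'-dimethyl-2,2'-binaphthalene-4,4'-diol
Product: 27 5,5'-bis(benzyloxy)-1,1'-bis(tert-butyldimethylsilyloxy)-4,4'-dimethoxy-7,7'-dimethyl-2,2'-binaphthalene
Conditions: MeI, K2CO3, acetone, reflux, Ar
Reagents that add atoms: iodomethane, CI
Why: Williamson methylation of the two free naphthols under anhydrous carbonate conditions, which the hindered aryl silyl ethers at C1 (flanked by the C2 aryl group and the peri hydrogen) and the benzyl ethers tolerate.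

Step 12
Reactants: 27 5,5'-bis(benzyloxy)-1,1'-bis(tert-butyldimethylsilyloxy)-4,4'-dimethoxy-7,7'-dimethyl-2,2'-binaphthalene
Product: 28 5,5'-bis(benzyloxy)-4,4'-dimethoxy-7,7'-dimethyl-2,2'-binaphthalene-1,1'-diol
Conditions: Bu4NF, AcOH, THF (degassed), 0 °C, Ar
Reagents that add atoms: none
Why: Fluoride-induced cleavage of aryl silyl ethers is fast at low temperature, and buffering with acetic acid under exclusion of oxygen keeps the electron-rich 4-methoxy-1-naphthol units from being oxidised as their naphtholates.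

Step 13
Reactants: 28 5,5'-bis(benzyloxy)-4,4'-dimethoxy-7,7'-dimethyl-2,2'-binaphthalene-1,1'-diol
Product: 29 4,4'-dimethoxy-7,7'-dimethyl-2,2'-binaphthalene-1,1',5,5'-tetraol (CNP0204479.0)
Conditions: H2 (1 atm), Pd/C, EtOAc–MeOH, rt
Reagents that add atoms: none
Why: Catalytic hydrogenolysis removes both aryl benzyl ethers without touching the methyl ethers or the naphthalene rings at ambient pressure, and the reducing medium protects the oxidation-prone tetraol, which is why this step is placed last.

**Compound list**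
1 | orcinol (5-methylbenzene-1,3-diol) | Cc1cc(O)cc(O)c1 | starting material
2 | 2-iodo-5-methylbenzene-1,3-diol | Cc1cc(O)c(I)c(O)c1 | intermediate
3 | 3-(benzyloxy)-2-iodo-5-methylphenol | Cc1cc(O)c(I)c(OCc2ccccc2)c1 | intermediate
4 | 3-(benzyloxy)-2-iodo-5-methylphenyl trifluoromethanesulfonate | Cc1cc(OCc2ccccc2)c(I)c(OS(=O)(=O)C(F)(F)F)c1 | intermediate
5 | tris(trimethylsilyloxy)ethene | C[Si](C)(C)OC=C(O[Si](C)(C)C)O[Si](C)(C)C | starting material
6 | 3-(benzyloxy)-2-lithio-5-methylphenyl trifluoromethanesulfonate | Cc1cc(OCc2ccccc2)c([Li])c(OS(=O)(=O)C(F)(F)F)c1 | intermediate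
7 | 3-(benzyloxy)-5-methylbenzyne | CC1=CC#CC(OCc2ccccc2)=C1 | intermediate
8 | 2-(benzyloxy)-4-methyl-7,8,8-tris(trimethylsilyloxy)bicyclo[4.2.0]octa-1,3,5-triene (racemic) | Cc1cc(OCc2ccccc2)c2c(c1)C(O[Si](C)(C)C)C2(O[Si](C)(C)C)O[Si](C)(C)C | intermediate
9 | 5-(benzyloxy)-8-hydroxy-3-methylbicyclo[4.2.0]octa-1,3,5-trien-7-one (racemic) | Cc1cc(OCc2ccccc2)c2c(c1)C(O)C2=O | intermediate
10 | 2-(benzyloxy)-8,8-dimethoxy-4-methylbicyclo[4.2.0]octa-1,3,5-trien-7-ol (racemic) | Cc1cc(OCc2ccccc2)c2c(c1)C(O)C2(OC)OC | intermediate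
11 | 2-(benzyloxy)-8,8-dimethoxy-4-methylbicyclo[4.2.0]octa-1,3,5-trien-7-one | Cc1cc(OCc2ccccc2)c2c(c1)C(=O)C2(OC)OC | intermediate
12 | 1,4-dichlorobut-2-yne | ClCC#CCCl | starting material
13 | 2,3-bis(trimethylstannyl)buta-1,3-diene | C=C([Sn](C)(C)C)C(=C)[Sn](C)(C)C | intermediate
14 | 2-lithio-3-(trimethylstannyl)buta-1,3-diene | [Li]C(=C)C(=C)[Sn](C)(C)C | intermediate
15 | lithium 2-(benzyloxy)-8,8-dimethoxy-4-methyl-7-[3-(trimethylstannyl)buta-1,3-dien-2-yl]bicyclo[4.2.0]octa-1,3,5-trien-7-olate | [Li]OC1(C(=C)C(=C)[Sn](C)(C)C)c2cc(C)cc(OCc3ccccc3)c2C1(OC)OC | intermediate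
16 | lithium 2-(benzyloxy)-7-(3-lithiobuta-1,3-dien-2-yl)-8,8-dimethoxy-4-methylbicyclo[4.2.0]octa-1,3,5-trien-7-olate | [Li]OC1(C(=C)C([Li])=C)c2cc(C)cc(OCc3ccccc3)c2C1(OC)OC | intermediate
17 | dilithium dialkoxide of diol 18 | [Li]OC1(C(=C)C(=C)C2(O[Li])c3cc(C)cc(OCc4ccccc4)c3C2(OC)OC)c2cc(C)cc(OCc3ccccc3)c2C1(OC)OC | intermediate
18 | 7,7'-(buta-1,3-diene-2,3-diyl)bis[2-(benzyloxy)-8,8-dimethoxy-4-methylbicyclo[4.2.0]octa-1,3,5-trien-7-ol] (meso and dl mixture) | OC1(C(=C)C(=C)C2(O)c3cc(C)cc(OCc4ccccc4)c3C2(OC)OC)c2cc(C)cc(OCc3ccccc3)c2C1(OC)OC | intermediate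
19 | 2,3-bis[2-(benzyloxy)-7-(tert-butyldimethylsilyloxy)-8,8-dimethoxy-4-methylbicyclo[4.2.0]octa-1,3,5-trien-7-yl]buta-1,3-diene (meso and dl mixture) | COC1(OC)c2c(OCc3ccccc3)cc(C)cc2C1(O[Si](C)(C)C(C)(C)C)C(=C)C(=C)C1(O[Si](C)(C)C(C)(C)C)c2cc(C)cc(OCc3ccccc3)c2C1(OC)OC | intermediate
20 | 2,3-bis[2-(benzyloxy)-7-(tert-butyldimethylsilyloxy)-4-methyl-8-oxobicyclo[4.2.0]octa-1,3,5-trien-7-yl]buta-1,3-diene (meso and dl mixture) | C=C(C(=C)C1(O[Si](C)(C)C(C)(C)C)C(=O)c2c(OCc3ccccc3)cc(C)cc21)C1(O[Si](C)(C)C(C)(C)C)C(=O)c2c(OCc3ccccc3)cc(C)cc21 | intermediate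
21 | first o-quinoid vinylketene: one four-membered ring of 20 opened between C1 and C4, giving a cyclohexa-2,4-diene with exocyclic C4a=C4=O and (E)-C8a=C1(OTBS); the dienyl group on C1 lies cis to the ketene and carries the intact second benzocyclobutenone | O=C=C1C(OCc2ccccc2)=CC(C)=C/C1=C(\O[Si](C)(C)C(C)(C)C)C(=C)C(=C)C1(O[Si](C)(C)C(C)(C)C)C(=O)c2c(OCc3ccccc3)cc(C)cc21 | intermediate
22 | first keto tautomer: 8-(benzyloxy)-4-(tert-butyldimethylsilyloxy)-6-methyl-3-{1-[2-(benzyloxy)-7-(tert-butyldimethylsilyloxy)-4-methyl-8-oxobicyclo[4.2.0]octa-1,3,5-trien-7-yl]ethenyl}naphthalen-1(2H)-one | O=C1CC(C(=C)C2(O[Si](C)(C)C(C)(C)C)C(=O)c3c(OCc4ccccc4)cc(C)cc32)=C(O[Si](C)(C)C(C)(C)C)c2cc(C)cc(OCc3ccccc3)c21 | intermediate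
23 | half-expanded naphthol (target numbering): 5-(benzyloxy)-1-(tert-butyldimethylsilyloxy)-7-methyl-2-{1-[2-(benzyloxy)-7-(tert-butyldimethylsilyloxy)-4-methyl-8-oxobicyclo[4.2.0]octa-1,3,5-trien-7-yl]ethenyl}naphthalen-4-ol | Oc1cc(C(=C)C2(O[Si](C)(C)C(C)(C)C)C(=O)c3c(OCc4ccccc4)cc(C)cc32)c(O[Si](C)(C)C(C)(C)C)c2cc(C)cc(OCc3ccccc3)c12 | intermediate
24 | second o-quinoid vinylketene: remaining four-membered ring of 23 opened between C1' and C4', with exocyclic C4a'=C4'=O and (E)-C8a'=C1'(OTBS); the 1-(naphthyl)ethenyl group lies cis to the ketene | Oc1cc(C(=C)C(/O[Si](C)(C)C(C)(C)C)=C2/C=C(C)C=C(OCc3ccccc3)C2=C=O)c(O[Si](C)(C)C(C)(C)C)c2cc(C)cc(OCc3ccccc3)c12 | intermediate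
25 | second keto tautomer: 8-(benzyloxy)-3-[5-(benzyloxy)-1-(tert-butyldimethylsilyloxy)-4-hydroxy-7-methylnaphthalen-2-yl]-4-(tert-butyldimethylsilyloxy)-6-methylnaphthalen-1(2H)-one | Oc1cc(C2=C(O[Si](C)(C)C(C)(C)C)c3cc(C)cc(OCc4ccccc4)c3C(=O)C2)c(O[Si](C)(C)C(C)(C)C)c2cc(C)cc(OCc3ccccc3)c12 | intermediate
26 | 5,5'-bis(benzyloxy)-1,1'-bis(tert-butyldimethylsilyloxy)-7,7'-dimethyl-2,2'-binaphthalene-4,4'-diol | Oc1cc(-c2cc(O)c3c(OCc4ccccc4)cc(C)cc3c2O[Si](C)(C)C(C)(C)C)c(O[Si](C)(C)C(C)(C)C)c2cc(C)cc(OCc3ccccc3)c12 | intermediate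
27 | 5,5'-bis(benzyloxy)-1,1'-bis(tert-butyldimethylsilyloxy)-4,4'-dimethoxy-7,7'-dimethyl-2,2'-binaphthalene | COc1cc(-c2cc(OC)c3c(OCc4ccccc4)cc(C)cc3c2O[Si](C)(C)C(C)(C)C)c(O[Si](C)(C)C(C)(C)C)c2cc(C)cc(OCc3ccccc3)c12 | intermediate
28 | 5,5'-bis(benzyloxy)-4,4'-dimethoxy-7,7'-dimethyl-2,2'-binaphthalene-1,1'-diol | COc1cc(-c2cc(OC)c3c(OCc4ccccc4)cc(C)cc3c2O)c(O)c2cc(C)cc(OCc3ccccc3)c12 | intermediate
29 | 4,4'-dimethoxy-7,7'-dimethyl-2,2'-binaphthalene-1,1',5,5'-tetraol (CNP0204479.0) | COc1cc(-c2cc(OC)c3c(O)cc(C)cc3c2O)c(O)c2cc(C)cc(O)c12 | target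

**Step count**
- Total step count: 13.
- Longest linear sequence: 12 steps (steps 1–5 and 7–13). Step 6 is a one-step side branch.

**Steps most likely to fail**

**Step 7 (double addition to the diene core).**
- What may go wrong:
  - The second tin–lithium exchange may remain incomplete next to the bulky alkoxide.
  - The first alkoxide may begin oxyanion-driven ring opening before the sequence is finished.
  - The second, very congested 1,2-addition may be too slow.
- Fallback, from 11 back to 18: a Barbier-type double SE2' addition replaces the alkenyllithium chemistry.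
  - 1,4-Dibromobut-2-yne and indium powder in anhydrous THF–DMF convert a first equivalent of 11, through the γ-carbon of the propargylindium species, into 2-(benzyloxy)-7-[1-(bromomethyl)propa-1,2-dien-1-yl]-8,8-dimethoxy-4-methylbicyclo[4.2.0]octa-1,3,5-trien-7-ol F1.
  - Insertion of indium into the remaining C–Br bond gives a buta-2,3-dienylindium. It adds to a second equivalent of 11 through the central allene carbon and delivers diol 18 without strongly basic alkoxides.

**Step 10 (twofold thermolysis).**
- What may go wrong: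
  - The reaction may stall after one ring expansion.
  - Steric compression may erode the inward rotation of the bulky alkenyl group.
  - The ketene may be intercepted by phenolic product faster than it cyclises.
- Fallback, from 11 back to 28: the ring expansion is done on a monomer and the biaryl bond is made last.
  - Vinylmagnesium bromide adds to 11 at −78 °C to give 2-(benzyloxy)-7-ethenyl-8,8-dimethoxy-4-methylbicyclo[4.2.0]octa-1,3,5-trien-7-ol F2.
  - Heating in toluene effects 4π-opening and 6π-closure to 5-(benzyloxy)-4,4-dimethoxy-7-methyl-3,4-dihydronaphthalen-1(2H)-one F3.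
  - Catalytic CSA expels methanol and gives 5-(benzyloxy)-4-methoxy-7-methylnaphthalen-1-ol F4.
  - Oxidative phenol coupling with Ag2O in CH2Cl2, at the only free position ortho to the hydroxyl, gives (E)-5,5'-bis(benzyloxy)-4,4'-dimethoxy-7,7'-dimethyl-[2,2'-binaphthalenylidene]-1,1'-dione F5.
  - Aqueous Na2S2O4 reduces F5 to 28.

**Step 9 (ketal hydrolysis).**
- What may go wrong:
  - The hindered, inductively deactivated ketals may hydrolyse more slowly than the silyl ethers are lost.
  - The acid may attack the diene before hydrolysis is complete.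
- Fallback, from 18 back to 28: the ketals are not removed. The ketal carbon itself serves as the C4 terminus, so a ketene acetal takes the place of the ketene and the C3–C4 closure is kept.
  - Diol 18 is deprotonated with n-BuLi (2 equiv) in THF at −78 °C and allowed to warm. Oxyanion-accelerated 4π-opening and 6π-closure in both halves should give, after protonation, 5,5'-bis(benzyloxy)-4,4,4',4'-tetramethoxy-7,7'-dimethyl-3,3',4,4'-tetrahydro-[2,2'-binaphthalene]-1,1'(2H,2'H)-dione F6.
  - Catalytic CSA then expels one methanol per half and aromatises F6 to 28.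

**Further compounds**
F1 | step 7 | 2-(benzyloxy)-7-[1-(bromomethyl)propa-1,2-dien-1-yl]-8,8-dimethoxy-4-methylbicyclo[4.2.0]octa-1,3,5-trien-7-ol (racemic) | C=C=C(CBr)C1(O)c2cc(C)cc(OCc3ccccc3)c2C1(OC)OC
F2 | step 10 | 2-(benzyloxy)-7-ethenyl-8,8-dimethoxy-4-methylbicyclo[4.2.0]octa-1,3,5-trien-7-ol (racemic) | C=CC1(O)c2cc(C)cc(OCc3ccccc3)c2C1(OC)OC
F3 | step 10 | 5-(benzyloxy)-4,4-dimethoxy-7-methyl-3,4-dihydronaphthalen-1(2H)-one | COC1(OC)CCC(=O)c2cc(C)cc(OCc3ccccc3)c21
F4 | step 10 | 5-(benzyloxy)-4-methoxy-7-methylnaphthalen-1-ol | COc1ccc(O)c2cc(C)cc(OCc3ccccc3)c12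
F5 | step 10 | (E)-5,5'-bis(benzyloxy)-4,4'-dimethoxy-7,7'-dimethyl-[2,2'-binaphthalenylidene]-1,1'-dione | COC1=C/C(=C2/C=C(OC)c3c(OCc4ccccc4)cc(C)cc3C2=O)C(=O)c2cc(C)cc(OCc3ccccc3)c21
F6 | step 9 | 5,5'-bis(benzyloxy)-4,4,4',4'-tetramethoxy-7,7'-dimethyl-3,3',4,4'-tetrahydro-[2,2'-binaphthalene]-1,1'(2H,2'H)-dione (diastereomer mixture) | COC1(OC)CC(C2CC(OC)(OC)c3c(OCc4ccccc4)cc(C)cc3C2=O)C(=O)c2cc(C)cc(OCc3ccccc3)c21
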